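**Retrosynthetic overview**

1. The target is 2-(guaiazulen-3-yl)-3,7-dimethyl-4-isobutyryl-1H-inden-1-one. The five-membered ring is cut at C1–C2 and C3–C3a together, giving a C-aryl N-tert-butyl nitrone (C1 at aldehyde level, C3a still C–H) and 3-(prop-1-ynyl)guaiazulene (the C2≡C3 unit carrying azulenyl and methyl).
2. Enabling feature: C3a–H is the only ring hydrogen ortho to the C1 carbon on C7a (C7 is blocked by its methyl group) and lies between the carbonyl-bearing carbons C7a and C4. The two alkyne substituents (guaiazulenyl flanked by its own C4 methyl, versus methyl) differ so much in size that one insertion orientation is strongly preferred.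
3. The nitrone comes from 5-bromo-2-methylbenzaldehyde (dioxolane, Br–Li exchange and Weinreb acylation with deprotection in the same flask, condensation with t-BuNHOH). The alkyne comes from guaiazulene (Vilsmeier–Haack formylation at C3, Corey–Fuchs homologation with MeI quench).
4. Ring order: the benzene ring and the azulene bicycle are bought. The enone ring of the indenone is the only ring made, in the last step, which also joins the two halves and reaches the ketone level through the N–O bond without an external oxidant.

Key step: step 7

Remark: the target has no stereocentre and the C2–azulenyl bond is treated as a freely rotating axis, so no configuration is set; atom numbers follow 1H-inden-1-one for the indenone and 7-isopropyl-1,4-dimethylazulene for guaiazulene.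

**Route**

Step 1
Reactants: 1 5-bromo-2-methylbenzaldehyde
Product: 2 2-(5-bromo-2-methylphenyl)-1,3-dioxolane
Conditions: ethylene glycol, p-TsOH·H2O (cat.), toluene, reflux, Dean–Stark
Reagents that add atoms: ethylene glycol, OCCO
Why: Acid-catalysed acetalisation with azeotropic removal of water should mask the aldehyde as a dioxolane that is inert to the organolithium chemistry of step 2.

Step 2
Reactants: 2 2-(5-bromo-2-methylphenyl)-1,3-dioxolane
Product: 5 2-methyl-5-(2-methylpropanoyl)benzaldehyde, via aryllithium 3 (not isolated), via keto acetal 4 (not isolated)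
Conditions: n-BuLi, THF, −78 °C; then i-PrC(O)N(OMe)Me, −78 °C → 0 °C; then 2 M aq. HCl, rt
Reagents that add atoms: N-methoxy-N-methyl-2-methylpropanamide, CC(C)C(=O)N(C)OC; water, O (oxygen of the regenerated formyl group)
Why: Bromine–lithium exchange followed by a Weinreb ketone synthesis should acylate the aryllithium once through the chelated tetrahedral adduct, and the aqueous acid quench should collapse that adduct and hydrolyse the dioxolane in the same flask.

Step 3
Reactants: 5 2-methyl-5-(2-methylpropanoyl)benzaldehyde
Product: 6 (Z)-N-tert-butyl-1-[2-methyl-5-(2-methylpropanoyl)phenyl]methanimine N-oxide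
Conditions: t-BuNHOH·HCl, NaHCO3, 4 Å molecular sieves, CH2Cl2, rt
Reagents that add atoms: N-tert-butylhydroxylamine hydrochloride, CC(C)(C)NO.Cl
Why: Nitrone formation by condensation of an aldehyde with an N-alkylhydroxylamine should touch only the formyl group, since the hindered aryl isopropyl ketone does not form a ketonitrone under these conditions, and should give the thermodynamic Z isomer (aryl cis to oxygen).

Step 4
Reactants: 7 guaiazulene (7-isopropyl-1,4-dimethylazulene)
Product: 9 5-isopropyl-3,8-dimethylazulene-1-carbaldehyde (3-formylguaiazulene), via iminium chloride 8 (not isolated)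
Conditions: POCl3, DMF, 0 °C → rt; then 2 M aq. NaOH
Reagents that add atoms: N,N-dimethylformamide, CN(C)C=O (formyl carbon); water, O (carbonyl oxygen)
Why: Vilsmeier–Haack formylation should occur at C3, the only unsubstituted and most nucleophilic position of the five-membered ring of guaiazulene, and the iminium salt is hydrolysed on basic work-up.

Step 5
Reactants: 9 5-isopropyl-3,8-dimethylazulene-1-carbaldehyde
Product: 10 1-(2,2-dibromoethenyl)-5-isopropyl-3,8-dimethylazulene
Conditions: CBr4, PPh3, Zn dust, CH2Cl2, 0 °C → rt
Reagents that add atoms: carbon tetrabromide, BrC(Br)(Br)Br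
Why: Corey–Fuchs (Ramirez) dibromoolefination should convert the aldehyde into the gem-dibromoalkene, and the zinc variant keeps electrophilic bromophosphonium species away from the oxidisable azulene.

Step 6
Reactants: 10 1-(2,2-dibromoethenyl)-5-isopropyl-3,8-dimethylazulene
Product: 12 5-isopropyl-3,8-dimethyl-1-(prop-1-yn-1-yl)azulene, via lithium acetylide 11 (not isolated)
Conditions: n-BuLi (2.0 equiv), THF, −78 °C; then MeI, −78 °C → rt
Reagents that add atoms: iodomethane, CI
Why: In the second stage of the Corey–Fuchs sequence, bromine–lithium exchange and Fritsch–Buttenberg–Wiechell rearrangement give the alkyne, the second equivalent of base gives the lithium acetylide, and SN2 methylation should give the internal alkyne, with exactly two equivalents of base at low temperature sparing the acidic C4 methyl group.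

Step 7
Reactants: 6 (Z)-N-tert-butyl-1-[2-methyl-5-(2-methylpropanoyl)phenyl]methanimine N-oxide; 12 5-isopropyl-3,8-dimethyl-1-(prop-1-yn-1-yl)azulene
Product: 14 2-(5-isopropyl-3,8-dimethylazulen-1-yl)-3,7-dimethyl-4-(2-methylpropanoyl)-1H-inden-1-one (target), via N-tert-butyl ketimine 13 (not isolated)
Conditions: [(C5Me5)Rh(MeCN)3](SbF6)2 (5 mol %), CsO2CCMe3 (30 mol %), 1,4-dioxane, 80 °C, N2; then 10 % aq. citric acid, THF, rt
Reagents that add atoms: water, O (carbonyl oxygen at C1, through hydrolysis of ketimine 13)
Why: Pivalate-assisted metalation of C3a–H by trivalent rhodium, directed by the nitrone oxygen, should give a rhodacycle; syn-insertion of the alkyne into the Rh–aryl bond forms C3–C3a and leaves rhodium on the azulenyl-bearing carbon, addition of this alkenyl–rhodium bond to the nitrone carbon forms C1–C2, and the N–O bond then serves as internal oxidant (loss of the C1 hydrogen and of the oxygen on nitrogen) to give ketimine 13, which is hydrolysed on work-up. The closest known reaction type is the rhodium-catalysed, nitrone-directed C–H activation and [3+2] carboannulation of C-aryl nitrones with internal aryl alkyl alkynes to 2,3-disubstituted indenones, a C–H counterpart of the Larock indenone annulation. The five-membered ring is closed by a 5-exo-trig addition of the alkenyl carbon C2 to the C=N carbon C1 inside the rhodium chelate, and no stereocentre is formed. Site selectivity is needed and is secured by the substrate: C3a–H is the only hydrogen ortho to the nitrone because C7 carries a methyl group, which also turns the nitrone oxygen toward C3a, and the nitrone oxygen is a much stronger donor than the isobutyryl oxygen that could otherwise steer the metal to C5–H. The alkyne orientation is secured by size: the short new C–C bond forms at the methyl-bearing terminus and the long Rh–C bond at the terminus carrying the bulky guaiazulenyl group, while the reverse orientation would force that group against the isobutyryl group on C4. The ring closure should choose the rhodium-bound nitrone carbon over the hindered, unbound isopropyl ketone that flanks C3a on the other side.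

**Compound list**

1 | 5-bromo-2-methylbenzaldehyde | Cc1ccc(Br)cc1C=O | starting material
2 | 2-(5-bromo-2-methylphenyl)-1,3-dioxolane | Cc1ccc(Br)cc1C1OCCO1 | intermediate
3 | [3-(1,3-dioxolan-2-yl)-4-methylphenyl]lithium | [Li]c1ccc(C)c(C2OCCO2)c1 | intermediate (not isolated)
4 | 1-[3-(1,3-dioxolan-2-yl)-4-methylphenyl]-2-methylpropan-1-one | CC(C)C(=O)c1ccc(C)c(C2OCCO2)c1 | intermediate (not isolated)
5 | 2-methyl-5-(2-methylpropanoyl)benzaldehyde | CC(C)C(=O)c1ccc(C)c(C=O)c1 | intermediate
6 | (Z)-N-tert-butyl-1-[2-methyl-5-(2-methylpropanoyl)phenyl]methanimine N-oxide | CC(C)(C)/[N+]([O-])=C/c1cc(C(=O)C(C)C)ccc1C | intermediate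
7 | guaiazulene (7-isopropyl-1,4-dimethylazulene) | c1cc(C)c2cc(C(C)C)ccc(C)c1-2 | starting material
8 | N-[(5-isopropyl-3,8-dimethylazulen-1-yl)methylidene]-N-methylmethanaminium chloride | C[N+](C)=Cc1cc(C)c2cc(C(C)C)ccc(C)c1-2.[Cl-] | intermediate (not isolated)
9 | 5-isopropyl-3,8-dimethylazulene-1-carbaldehyde | O=Cc1cc(C)c2cc(C(C)C)ccc(C)c1-2 | intermediate
10 | 1-(2,2-dibromoethenyl)-5-isopropyl-3,8-dimethylazulene | BrC(Br)=Cc1cc(C)c2cc(C(C)C)ccc(C)c1-2 | intermediate
11 | [(5-isopropyl-3,8-dimethylazulen-1-yl)ethynyl]lithium | [Li]C#Cc1cc(C)c2cc(C(C)C)ccc(C)c1-2 | intermediate (not isolated)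
12 | 5-isopropyl-3,8-dimethyl-1-(prop-1-yn-1-yl)azulene | CC#Cc1cc(C)c2cc(C(C)C)ccc(C)c1-2 | intermediate
13 | 1-[1-(tert-butylimino)-2-(5-isopropyl-3,8-dimethylazulen-1-yl)-3,7-dimethyl-1H-inden-4-yl]-2-methylpropan-1-one (C=N geometry not fixed) | CC1=C(c2cc(C)c3cc(C(C)C)ccc(C)c2-3)C(=NC(C)(C)C)c2c(C)ccc(C(=O)C(C)C)c21 | intermediate (not isolated)
14 | 2-(5-isopropyl-3,8-dimethylazulen-1-yl)-3,7-dimethyl-4-(2-methylpropanoyl)-1H-inden-1-one | CC1=C(c2cc(C)c3cc(C(C)C)ccc(C)c2-3)C(=O)c2c(C)ccc(C(=O)C(C)C)c21 | target

**Summary**

Total step count: 7. Longest linear sequence: 4 steps (steps 1, 2, 3, 7 or steps 4, 5, 6, 7).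

**Steps most likely to fail**

Step 7 is the riskiest. The metalation has to take place at a C–H bond flanked on both sides by acyl-type carbons, so it may be slow or be diverted to ketone-directed metalation at C5–H. The cationic rhodium may also be tied up by π-complexation to the azulene, and insertion of the alkyne in the reverse orientation is a further, smaller risk. The fallback uses a prefunctionalised arene instead of C–H activation. It sets out from keto aldehyde 5: a Pd(OAc)2-catalysed ortho-C–H bromination with NBS through a transient imine directing group (catalytic 2-amino-5-chlorobenzotrifluoride; divalent palladium without a bulky cyclopentadienyl ligand) should give 2-bromo-6-methyl-3-(2-methylpropanoyl)benzaldehyde F1. A Larock indenone annulation of F1 with alkyne 12 (Pd(OAc)2, Na2CO3, n-Bu4NCl, DMF, 100 °C; oxidative addition to zerovalent palladium, syn-carbopalladation, addition of the alkenylpalladium to the aldehyde, β-hydride elimination) should then give 14 directly, so the route is rejoined at 14.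

Step 6 comes next. Butyllithium may add to the seven-membered ring of the azulene or deprotonate the acidic C4 methyl group, so that methylation takes place at the wrong carbon. The fallback avoids organolithium reagents and sets out from dibromoalkene 10: dehydrobromination with n-Bu4NF·3H2O in DMF at 60 °C should give 1-(bromoethynyl)-5-isopropyl-3,8-dimethylazulene F2. A Negishi coupling of F2 with MeZnCl (Pd(PPh3)4 cat., THF, rt) should give alkyne 12, where the route is rejoined.

Step 5 is third. The formyl group is deactivated by the electron-rich five-membered ring, so the Wittig-type addition may stall, and bromine-transfer species may brominate or oxidise the azulene. The fallback is a direct C–H alkynylation that needs no aldehyde and sets out from guaiazulene 7: electrophilic alkynylation at C3 with 1-[(triisopropylsilyl)ethynyl]-1,2-benziodoxol-3(1H)-one under AuCl catalysis, a reaction type known for azulenes, should give triisopropyl[(5-isopropyl-3,8-dimethylazulen-1-yl)ethynyl]silane F3. Desilylation with n-Bu4NF in THF should give 1-ethynyl-5-isopropyl-3,8-dimethylazulene F4. Deprotonation with LiN(SiMe3)2 (1.0 equiv, THF, −78 °C) to lithium acetylide 11 and quenching with MeI should give alkyne 12, where the route is rejoined with steps 4 to 6 bypassed.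

**Further compounds**

F1 | step 7 | 2-bromo-6-methyl-3-(2-methylpropanoyl)benzaldehyde | CC(C)C(=O)c1ccc(C)c(C=O)c1Br
F2 | step 6 | 1-(bromoethynyl)-5-isopropyl-3,8-dimethylazulene | BrC#Cc1cc(C)c2cc(C(C)C)ccc(C)c1-2
F3 | step 5 | triisopropyl[(5-isopropyl-3,8-dimethylazulen-1-yl)ethynyl]silane | CC(C)[Si](C#Cc1cc(C)c2cc(C(C)C)ccc(C)c1-2)(C(C)C)C(C)C
F4 | step 5 | 1-ethynyl-5-isopropyl-3,8-dimethylazulene | C#Cc1cc(C)c2cc(C(C)C)ccc(C)c1-2
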